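**Strategy.** Ring B is disconnected at C4–C5 and C5–C6. Its hydroxyl on C2 lies para to the unsubstituted C5, and C5 is flanked by the bromine-bearing carbons C4 and C6. This pattern arises when nitromethane exchanges the ring oxygen of a 3-aryloxy-4-pyranone for a nitro-bearing carbon. In one operation the key step builds the benzene ring B: the pyranone carbonyl becomes the C2 phenol, the aryloxy carbon becomes C1, and a nitro group is installed at C5. After reduction, its nitrogen steers both bromine atoms onto C4 and C6 and is then excised by deamination. The precursor is 3-(2,4-dibromo-6-methoxyphenoxy)-4H-pyran-4-one, with ring A and the diaryl ether already complete.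

Key step: step 4

Remark: ring B carries the target numbering throughout (C1 ether oxygen, C2 oxygen function, C5 the carbon supplied by nitromethane). The target has no stereocentre. The phenol is masked as a pivalate because an ester of a 4-nitrophenol must not act as an acyl donor.

**Step 1**
Reactants: 1 guaiacol (2-methoxyphenol)
Product: 2 2,4-dibromo-6-methoxyphenol
Conditions: Br2 (2.05 equiv), AcOH, 10 °C → rt; aq NaHSO3 quench
Reagents that add atoms: bromine, BrBr
Why: Electrophilic aromatic bromination in which the free hydroxyl outranks the methoxyl as director, so the two bromine atoms should enter para and ortho to OH, the pattern ring A needs, while a third substitution is much slower.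

**Step 2**
Reactants: 2 2,4-dibromo-6-methoxyphenol; 3 chloroacetone
Product: 4 1-(2,4-dibromo-6-methoxyphenoxy)propan-2-one
Conditions: K2CO3, KI (cat.), acetone, reflux
Reagents that add atoms: none
Why: Williamson ether synthesis, in which the phenoxide displaces halide from the reactive α-halo ketone by SN2 (iodide exchange in situ), an O-alkylation that tolerates the two ortho substituents.

**Step 3**
Reactants: 4 1-(2,4-dibromo-6-methoxyphenoxy)propan-2-one; 5 N,N-dimethylformamide dimethyl acetal
Product: 8 3-(2,4-dibromo-6-methoxyphenoxy)-4H-pyran-4-one, via mono-enaminone 6 (not isolated), via bis-enaminone 7 (not isolated)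
Conditions: 5 (5 equiv), neat, 120 °C, MeOH distilled off; concentrate; then 2 M HCl, THF, 50 °C
Reagents that add atoms: water, O
Why: Amide-acetal condensation at both α-positions of the ketone (the activated OCH2 first, the methyl on continued heating), then acid hydrolysis of one enamine and cyclocondensation of the resulting enol onto the other enaminone carbon with loss of dimethylamine, the established passage from 1,5-bis(dimethylamino)penta-1,4-dien-3-ones to 4-pyranones.

**Step 4**
Reactants: 8 3-(2,4-dibromo-6-methoxyphenoxy)-4H-pyran-4-one; 9 nitromethane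
Product: 10 2-(2,4-dibromo-6-methoxyphenoxy)-4-nitrophenol
Conditions: MeNO2 (3 equiv), KOtBu (3 equiv), tBuOH/THF, 0 °C → 50 °C; then 1 M HCl
Reagents that add atoms: none
Why: Potassium nitronate adds in Michael fashion to C2 or C6 of the vinylogous ester 8, the adduct opens by retro-oxa-Michael cleavage of its C–O1 bond (equivalently, electrocyclic opening of the 2H-pyran enolate) to a nitromethyl dienone whose former ring oxygen is now a formyl enolate, and the nitronate carbon then closes onto that formyl carbon before water is lost and the ring tautomerizes to the arene. The closest known reaction type is the base-mediated reaction of 4-pyranones and pyrylium salts with nitromethane to give 4-nitrophenols and nitroarenes, an addition, ring-opening and ring-closure sequence that swaps the ring oxygen for carbon. Ring B closes by a 6-exo-trig intramolecular Henry (nitro-aldol) addition, which forms the second of the two new bonds (C4–C5 and C5–C6), the first having been made in the Michael step, and aromatization should make the sequence irreversible. No stereocentre is created. The step needs 1,4-attack at C2/C6 rather than 1,2-attack at the carbonyl carbon or degradation of the ring by oxygen bases: both positions are unsubstituted β-carbons of the vinylogous ester, attack at either converges on the same product, and the hindered tert-butoxide leaves the nitronate as the only competent nucleophile. The ether oxygen on pyranone C3 is a spectator, so C3 becomes C1, the carbonyl carbon becomes C2 (OH) and the nitro carbon ends para to the hydroxyl.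

**Step 5**
Reactants: 10 2-(2,4-dibromo-6-methoxyphenoxy)-4-nitrophenol
Product: 11 2-(2,4-dibromo-6-methoxyphenoxy)-4-nitrophenyl 2,2-dimethylpropanoate
Conditions: PivCl, Et3N, DMAP (cat.), CH2Cl2, 0 °C → rt
Reagents that add atoms: pivaloyl chloride, CC(C)(C)C(Cl)=O
Why: DMAP-catalysed O-acylation (nucleophilic acyl substitution); the tert-butyl group should keep the resulting nitrophenyl ester from transferring its acyl group to the aniline of step 6 and let it survive the aqueous acid of step 8.

**Step 6**
Reactants: 11 2-(2,4-dibromo-6-methoxyphenoxy)-4-nitrophenyl 2,2-dimethylpropanoate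
Product: 12 4-amino-2-(2,4-dibromo-6-methoxyphenoxy)phenyl 2,2-dimethylpropanoate
Conditions: Fe powder, AcOH/EtOH, 60 °C
Reagents that add atoms: none
Why: Béchamp-type dissolving-metal reduction of the nitro group, which should leave the aryl bromides, the diaryl ether and the pivalate untouched, whereas catalytic hydrogenation would risk hydrodebromination.

**Step 7**
Reactants: 12 4-amino-2-(2,4-dibromo-6-methoxyphenoxy)phenyl 2,2-dimethylpropanoate
Product: 13 4-amino-3,5-dibromo-2-(2,4-dibromo-6-methoxyphenoxy)phenyl 2,2-dimethylpropanoate
Conditions: NBS (2.05 equiv), MeCN, 0 °C → rt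
Reagents that add atoms: N-bromosuccinimide, O=C1CCC(=O)N1Br
Why: Electrophilic aromatic bromination directed by the free amino group: its para position is blocked by the ester oxygen, its two ortho positions (C4 and C6 of ring B, also para and ortho to the ether oxygen) are open and strongly activated, and C3 and the doubly brominated ring A are far less reactive, so two equivalents should stop at the dibromide.

**Step 8**
Reactants: 13 4-amino-3,5-dibromo-2-(2,4-dibromo-6-methoxyphenoxy)phenyl 2,2-dimethylpropanoate
Product: 15 3,5-dibromo-2-(2,4-dibromo-6-methoxyphenoxy)phenyl 2,2-dimethylpropanoate, via diazonium hydrogen sulfate 14 (not isolated)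
Conditions: NaNO2, H2SO4, AcOH/H2O, 0–5 °C; then 50% aq H3PO2, 0 °C → rt
Reagents that add atoms: none
Why: Diazotization followed by hydrodediazoniation with hypophosphorous acid (Kornblum-type reductive deamination, a radical chain with H3PO2 as hydrogen donor); the flanking bromine atoms hinder azo coupling, and the aryl bromides, ether and pivalate are inert to cold aqueous acid.

**Step 9**
Reactants: 15 3,5-dibromo-2-(2,4-dibromo-6-methoxyphenoxy)phenyl 2,2-dimethylpropanoate
Product: 16 3,5-dibromo-2-(2,4-dibromo-6-methoxyphenoxy)phenol
Conditions: LiOH, THF/H2O, rt; then 1 M HCl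
Reagents that add atoms: none
Why: Saponification of an aryl ester, in which the electron-poor dibromophenoxide is a good leaving group, so hydroxide should cleave even the pivalate under mild conditions while nothing else in the molecule is base-labile.

**Compound list**
1 | guaiacol (2-methoxyphenol) | COc1ccccc1O | starting material
2 | 2,4-dibromo-6-methoxyphenol | COc1cc(Br)cc(Br)c1O | intermediate
3 | chloroacetone | CC(=O)CCl | starting material
4 | 1-(2,4-dibromo-6-methoxyphenoxy)propan-2-one | CC(=O)COc1c(Br)cc(Br)cc1OC | intermediate
5 | N,N-dimethylformamide dimethyl acetal | COC(OC)N(C)C | starting material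
6 | (Z)-3-(2,4-dibromo-6-methoxyphenoxy)-4-(dimethylamino)but-3-en-2-one (mono-enaminone; geometry as expected for a push–pull alkene) | CC(=O)/C(Oc1c(Br)cc(Br)cc1OC)=C/N(C)C | intermediate
7 | (1Z,4E)-2-(2,4-dibromo-6-methoxyphenoxy)-1,5-bis(dimethylamino)penta-1,4-dien-3-one (bis-enaminone) | CN(C)/C=C/C(=O)/C(Oc1c(Br)cc(Br)cc1OC)=C/N(C)C | intermediate
8 | 3-(2,4-dibromo-6-methoxyphenoxy)-4H-pyran-4-one | COc1cc(Br)cc(Br)c1Oc1coccc1=O | intermediate
9 | nitromethane | C[N+](=O)[O-] | starting material
10 | 2-(2,4-dibromo-6-methoxyphenoxy)-4-nitrophenol | COc1cc(Br)cc(Br)c1Oc1cc([N+](=O)[O-])ccc1O | intermediate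
11 | 2-(2,4-dibromo-6-methoxyphenoxy)-4-nitrophenyl 2,2-dimethylpropanoate | COc1cc(Br)cc(Br)c1Oc1cc([N+](=O)[O-])ccc1OC(=O)C(C)(C)C | intermediate
12 | 4-amino-2-(2,4-dibromo-6-methoxyphenoxy)phenyl 2,2-dimethylpropanoate | COc1cc(Br)cc(Br)c1Oc1cc(N)ccc1OC(=O)C(C)(C)C | intermediate
13 | 4-amino-3,5-dibromo-2-(2,4-dibromo-6-methoxyphenoxy)phenyl 2,2-dimethylpropanoate | COc1cc(Br)cc(Br)c1Oc1c(Br)c(N)c(Br)cc1OC(=O)C(C)(C)C | intermediate
14 | 2,6-dibromo-3-(2,4-dibromo-6-methoxyphenoxy)-4-(2,2-dimethylpropanoyloxy)benzenediazonium hydrogen sulfate | COc1cc(Br)cc(Br)c1Oc1c(Br)c([N+]#N)c(Br)cc1OC(=O)C(C)(C)C.OS(=O)(=O)[O-] | intermediate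
15 | 3,5-dibromo-2-(2,4-dibromo-6-methoxyphenoxy)phenyl 2,2-dimethylpropanoate | COc1cc(Br)cc(Br)c1Oc1c(Br)cc(Br)cc1OC(=O)C(C)(C)C | intermediate
16 | 3,5-dibromo-2-(2,4-dibromo-6-methoxyphenoxy)phenol | COc1cc(Br)cc(Br)c1Oc1c(O)cc(Br)cc1Br | target

**Total step count:** 9
**Longest linear sequence:** 9 steps (guaiacol 1 to target 16)

**Steps most likely to fail**

1. Step 4. Base-induced degradation of the 2,6-unsubstituted pyranone (ring opening by oxygen bases, oligomerization of the formyl enolate) or a second Michael addition of nitromethane to the open-chain dienone may outrun the Henry closure. The fallback abandons the pyranone and builds the diaryl ether directly; it sets out from phenol 2 and comes back at the target 16. Phenol 2 is arylated by nucleophilic aromatic substitution with commercially available 3,5-dibromo-2-fluorobenzaldehyde (O=Cc1cc(Br)cc(Br)c1F; K2CO3, DMF, 100 °C), the fluoride being activated by the ortho formyl group. This should give 3,5-dibromo-2-(2,4-dibromo-6-methoxyphenoxy)benzaldehyde F1. Baeyer–Villiger (Dakin-type) oxidation with mCPBA in CH2Cl2, aryl migration being assisted by the ortho aryloxy oxygen, should convert it into 3,5-dibromo-2-(2,4-dibromo-6-methoxyphenoxy)phenyl formate F2. Methanolysis (KHCO3 cat., MeOH, rt) then releases 16.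

2. Step 3. The second aminomethylenation, at the methyl group of the vinylogous amide, may stall, leaving the ring one carbon short at the cyclization stage. The fallback sets out from ketone 4 and comes back at pyranone 8, introducing the last carbon by Claisen formylation instead. Ketone 4 is condensed with 5 (1.2 equiv, toluene, 80 °C) only as far as the mono-enaminone 6, which is isolated. Deprotonation of its methyl group and formylation (ethyl formate, KOtBu, THF, 0 °C → rt) should give (Z)-4-(2,4-dibromo-6-methoxyphenoxy)-5-(dimethylamino)-3-oxopent-4-enal F3 as its enolate. Acidification (2 M HCl, THF, 50 °C) cyclizes it to 8 with loss of dimethylamine.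

3. Step 8. Diazotization of the weakly basic, doubly ortho-brominated amine may be incomplete in aqueous acid, and the diazonium ion may be lost to hydrolysis or triazene formation before it is reduced. The fallback sets out from amine 13 and comes back at 15, separating the two events under anhydrous nitrosation. Amine 13 is treated with NOBF4 in MeCN at −30 °C → 0 °C, and 2,6-dibromo-3-(2,4-dibromo-6-methoxyphenoxy)-4-(2,2-dimethylpropanoyloxy)benzenediazonium tetrafluoroborate F4 is precipitated with Et2O and isolated. The salt is then reduced in a separate operation (50% aq H3PO2, Cu2O cat., MeCN, 0 °C → rt) to 15.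

**Further compounds**
F1 | step 4 | 3,5-dibromo-2-(2,4-dibromo-6-methoxyphenoxy)benzaldehyde | COc1cc(Br)cc(Br)c1Oc1c(Br)cc(Br)cc1C=O
F2 | step 4 | 3,5-dibromo-2-(2,4-dibromo-6-methoxyphenoxy)phenyl formate | COc1cc(Br)cc(Br)c1Oc1c(Br)cc(Br)cc1OC=O
F3 | step 3 | (Z)-4-(2,4-dibromo-6-methoxyphenoxy)-5-(dimethylamino)-3-oxopent-4-enal | O=CCC(=O)/C(Oc1c(Br)cc(Br)cc1OC)=C/N(C)C
F4 | step 8 | 2,6-dibromo-3-(2,4-dibromo-6-methoxyphenoxy)-4-(2,2-dimethylpropanoyloxy)benzenediazonium tetrafluoroborate | COc1cc(Br)cc(Br)c1Oc1c(Br)c([N+]#N)c(Br)cc1OC(=O)C(C)(C)C.F[B-](F)(F)F
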